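- The closed, stirred, isothermal west flask holds substrate at c(substrate) = 0.10 M and has been followed up to 12.0 min; the question is how much dormant form it holds later.

- west: substrate 0.10 M; the very flask that is asked about, followed so far
- flask: substrate 0.10 M; time 30 min

west run (percent of the substrate charged)

| time / min | dormant form / % | ring / % |
|---|---|---|
| 1.00 | 4 | 1 |
| 2.00 | 7 | 3 |
| 3.00 | 11 | 6 |
| 6.00 | 16 | 11 |
| 12.0 | 24 | 14 |

(standard deviation of a reading: 1.5 percentage points)

- a reading or a percentage of ring counts all its forms, free or not

- amount of dormant form in percent of the substrate charged, at 6.0 min, 15 min and 30 min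

- The quantity to carry is the halving time of a species' gain, an apparent half-life: the time between the midpoints of two reading windows, divided by the number of halvings of the mean gain rate between them.
- Dormant form gains 0.0367 min⁻¹ of the charge up to 3.00 min, then 0.0133 min⁻¹ between 6.00 min and 12.0 min, so its halving time reads 5.14 min, with each reading scattered by 1.5 percentage points.
- Fastest rung: the same windows give ring a halving time of 3.75 min, shorter than that of dormant form, so the ring reading has nearly stalled at 14% by 12.0 min while that of dormant form still climbs.
- Slowest rung: the asked 30 min spans 5.84 halvings of dormant form's gain, so a continued exponential slowing leaves a tail after 12.0 min that can be summed.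
- The reckoning here keeps the reading 16% at 6.0 min and runs that tail on to 26.2% at 15 min and 30.0% at 30 min.
- The forecast says 16.5%, 27% and 33%, judging that “it may be levelling towards an equilibrium or a catalyst-limited plateau”; its last point stands higher than the reckoning here.
- The flask gives 17.6%, 27.6% and 29.9%.

    substrate → ring (k = 0.0280 min⁻¹)
    2 substrate → open dimer (k = 0.230 M⁻¹ min⁻¹)
    crystals ⇌ ring, rate k3*(cs3 - [ring]) while solid is left; crystals form when [ring] > cs3 (solubility = 0.0920 M, k = 1.30 min⁻¹)
    substrate ⇌ dormant form (K = 1.80, k = 0.0430 min⁻¹)
    ring → over-reaction product (k = 0.0830 min⁻¹)

- Substrate and dormant form relax by their own step with a half-life of 10.4 min, both directions of that step together, and the flask still holds 14.7% of substrate at 30.0 min. Counted in the carried halving time, 300 min is 58.4 halvings, yet the level of 29.9% does not stay: at that time the flask holds 3.55% of dormant form.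

(The readings are calculated on assumed constants, and the scatter is random.)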